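**Plan**

- Feature: the only stereocentre is C2 of ring C, a CH carbon bonded to O1, C3 and the 4-methoxyphenyl ring and lying β to the C4 ketone. Two hydrogens (on C2 and C3) are all that separate the target from a flat flavone.
- Retrosynthesis: cut the MOM mask on O5, then the C2–H and C3–H bonds (back to the C2=C3–C4=O enone), then the C8–prenyl bond (returned to O5 through a Cope and a Claisen shift), the O5–prenyl bond and the O7–CH3 bond, arriving at acacetin.
- Forward: rings A, B and C are all present in acacetin and no ring is formed. The order is O7 methylation, O5 prenylation, prenyl migration O5 → C6 → C8, MOM capping of O5, 1,4-reduction of ring C, MOM removal.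
- Stereochemistry: (2S) comes from catalyst-controlled hydride delivery to one face of C2 by a copper hydride carrying (S)-DTBM-SEGPHOS. Nothing after that step exposes C2 to base.

Key step: step 5

Assumption: by analogy with β-substituted cyclohexenones, the (S) enantiomer of DTBM-SEGPHOS is taken to deliver hydride to the face of C2 that gives the (2S) product. If the sense proves opposite, the (R) ligand is used with nothing else changed.

**Route**

Step 1
Reactants: 1 acacetin (5,7-dihydroxy-2-(4-methoxyphenyl)chromen-4-one); 2 methyl iodide
Product: 3 5-hydroxy-7-methoxy-2-(4-methoxyphenyl)chromen-4-one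
Conditions: MeI (1.1 equiv), K2CO3 (1.2 equiv), acetone, reflux
Reagents that add atoms: methyl iodide (compound 2), CI
Why: Williamson ether synthesis; the 7-hydroxyl is a vinylogous acid towards the C4 carbonyl and is deprotonated by K2CO3 far more readily than the 5-hydroxyl, which is held in a hydrogen bond to C4=O, so one equivalent of methyl iodide should alkylate O7 only.

Step 2
Reactants: 3 5-hydroxy-7-methoxy-2-(4-methoxyphenyl)chromen-4-one; 4 prenyl bromide (1-bromo-3-methylbut-2-ene)
Product: 5 7-methoxy-2-(4-methoxyphenyl)-5-(3-methylbut-2-enyloxy)chromen-4-one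
Conditions: prenyl bromide (1.5 equiv), K2CO3 (3 equiv), DMF, 50 °C
Reagents that add atoms: prenyl bromide (compound 4), CC(C)=CCBr
Why: Williamson ether synthesis under more forcing conditions; with O7 blocked, excess K2CO3 in DMF breaks the O5–H···O=C4 hydrogen bond and the phenoxide is O-alkylated at the primary carbon of the reactive allylic bromide.

Step 3
Reactants: 5 7-methoxy-2-(4-methoxyphenyl)-5-(3-methylbut-2-enyloxy)chromen-4-one
Product: 8 5-hydroxy-7-methoxy-2-(4-methoxyphenyl)-8-(3-methylbut-2-enyl)chromen-4-one, via C6 ortho-dienone 6 (not isolated), via C8 para-dienone 7 (not isolated)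
Conditions: Eu(fod)3 (10 mol %; fod = 6,6,7,7,8,8,8-heptafluoro-2,2-dimethyloctane-3,5-dionate), NaHCO3, PhCl, 85 °C
Reagents that add atoms: none
Why: aromatic para-Claisen (Claisen–Cope) rearrangement catalysed by the oxophilic trivalent europium complex bound at O5 and C4=O; a [3,3] shift carries the allyl unit to C6 as a 1,1-dimethylallyl group (dienone 6), the crowded dienone undergoes a second [3,3] (Cope) shift to C8 that restores the linear prenyl group (dienone 7), and tautomerisation gives the chelated phenol, while NaHCO3 buffers adventitious acid.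

Step 4
Reactants: 8 5-hydroxy-7-methoxy-2-(4-methoxyphenyl)-8-(3-methylbut-2-enyl)chromen-4-one; 9 chloromethyl methyl ether
Product: 10 7-methoxy-5-(methoxymethoxy)-2-(4-methoxyphenyl)-8-(3-methylbut-2-enyl)chromen-4-one
Conditions: NaH (1.5 equiv), MOMCl (1.5 equiv), DMF, 0 °C → 25 °C
Reagents that add atoms: chloromethyl methyl ether (compound 9), COCCl
Why: MOM protection by O-alkylation of the sodium phenoxide with the highly electrophilic α-chloro ether; irreversible deprotonation by NaH overcomes the chelation of the 5-hydroxyl, and the flavone has no other acidic site.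

Step 5
Reactants: 10 7-methoxy-5-(methoxymethoxy)-2-(4-methoxyphenyl)-8-(3-methylbut-2-enyl)chromen-4-one
Product: 12 (2S)-7-methoxy-5-(methoxymethoxy)-2-(4-methoxyphenyl)-8-(3-methylbut-2-enyl)chroman-4-one, via silyl enol ether 11 (not isolated)
Conditions: Cu(OAc)2 (5 mol %), (S)-DTBM-SEGPHOS (5.5 mol %), (EtO)2MeSiH (3 equiv), toluene, 0 °C → 25 °C, no alcohol additive; then AcOH, THF–H2O, 0 °C
Reagents that add atoms: none
Why: Cu(OAc)2, the bisphosphine and the silane generate a ligated monovalent copper hydride that adds across the C2=C3–C4=O vinylogous ester of ring C with hydride to C2 and copper to the C4 oxygen, and σ-bond metathesis of the copper enolate with (EtO)2MeSiH releases silyl enol ether 11 and regenerates the hydride; mild aqueous acid then protonates C3. The closest known reaction type is the copper hydride catalysed asymmetric conjugate reduction of β,β-disubstituted cyclic enones and 2-substituted chromones with DTBM-SEGPHOS-type ligands, within which this 2-aryl, 5-oxygenated chromone is a demanding member. No ring is closed and no skeletal bond is formed; rings A, B and C pass through unchanged. The C2 stereocentre is set under catalyst control: the C2-symmetric bisphosphine shields one face of the planar enone, so hydride reaches C2 from the face that gives the (2S) arrangement of aryl, O1 and C3. The step needs 1,4- over 1,2-selectivity, chemoselectivity against the prenyl group and retention of the O1–C2 bond: the enone is the only polarised alkene, the trisubstituted prenyl alkene should not insert into the hindered copper hydride, and the MOM cap on O5 removes the acidic chelated phenol that would quench the hydride. Running without an alcohol keeps C4 masked as the silyl enol ether until work-up, so the copper enolate should neither expel the O1 phenoxide nor release a ketone that could be reduced further.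

Step 6
Reactants: 12 (2S)-7-methoxy-5-(methoxymethoxy)-2-(4-methoxyphenyl)-8-(3-methylbut-2-enyl)chroman-4-one
Product: 13 flowerine, (2S)-5-hydroxy-7-methoxy-2-(4-methoxyphenyl)-8-(3-methylbut-2-enyl)chroman-4-one
Conditions: HCl (1 M in MeOH), MeOH–THF, 25 °C
Reagents that add atoms: none
Why: acid-catalysed acetal cleavage (MOM removal by methanolysis); the O5 acetal peri to the C4 carbonyl is unusually labile because the liberated phenol is stabilised by chelation, the aryl methyl ethers are inert, the prenyl group has no free ortho-hydroxyl with which to cyclise, and C2 should hold its configuration in dilute acid at room temperature because flavanones racemise through base-induced ring opening.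

**Compound list**

1 | acacetin, 5,7-dihydroxy-2-(4-methoxyphenyl)chromen-4-one | COc1ccc(-c2cc(=O)c3c(O)cc(O)cc3o2)cc1 | starting material
2 | methyl iodide | CI | starting material
3 | 5-hydroxy-7-methoxy-2-(4-methoxyphenyl)chromen-4-one | COc1ccc(-c2cc(=O)c3c(O)cc(OC)cc3o2)cc1 | intermediate
4 | prenyl bromide, 1-bromo-3-methylbut-2-ene | CC(C)=CCBr | starting material
5 | 7-methoxy-2-(4-methoxyphenyl)-5-(3-methylbut-2-enyloxy)chromen-4-one | COc1ccc(-c2cc(=O)c3c(OCC=C(C)C)cc(OC)cc3o2)cc1 | intermediate
6 | C6 ortho-dienone, 7-methoxy-2-(4-methoxyphenyl)-6-(2-methylbut-3-en-2-yl)-6H-chromene-4,5-dione, racemic at C6, not isolated | COc1ccc(cc1)C1=CC(=O)C2=C(O1)C=C(OC)C(C2=O)C(C)(C)C=C | intermediate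
7 | C8 para-dienone, 7-methoxy-2-(4-methoxyphenyl)-8-(3-methylbut-2-enyl)-8H-chromene-4,5-dione, racemic at C8, not isolated | COc1ccc(cc1)C1=CC(=O)C2=C(O1)C(CC=C(C)C)C(OC)=CC2=O | intermediate
8 | 5-hydroxy-7-methoxy-2-(4-methoxyphenyl)-8-(3-methylbut-2-enyl)chromen-4-one | COc1ccc(-c2cc(=O)c3c(O)cc(OC)c(CC=C(C)C)c3o2)cc1 | intermediate
9 | chloromethyl methyl ether | COCCl | starting material
10 | 7-methoxy-5-(methoxymethoxy)-2-(4-methoxyphenyl)-8-(3-methylbut-2-enyl)chromen-4-one | COCOc1cc(OC)c(CC=C(C)C)c2oc(-c3ccc(OC)cc3)cc(=O)c12 | intermediate
11 | silyl enol ether, (2S)-4-[diethoxy(methyl)silyloxy]-7-methoxy-5-(methoxymethoxy)-2-(4-methoxyphenyl)-8-(3-methylbut-2-enyl)-2H-chromene, not isolated | COc1ccc([C@@H]2C=C(O[Si](C)(OCC)OCC)c3c(OCOC)cc(OC)c(CC=C(C)C)c3O2)cc1 | intermediate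
12 | (2S)-7-methoxy-5-(methoxymethoxy)-2-(4-methoxyphenyl)-8-(3-methylbut-2-enyl)chroman-4-one, (S)-5-O-MOM-flowerine | COc1ccc([C@@H]2CC(=O)c3c(OCOC)cc(OC)c(CC=C(C)C)c3O2)cc1 | intermediate
13 | flowerine, (2S)-5-hydroxy-7-methoxy-2-(4-methoxyphenyl)-8-(3-methylbut-2-enyl)chroman-4-one | COc1ccc([C@@H]2CC(=O)c3c(O)cc(OC)c(CC=C(C)C)c3O2)cc1 | target

**Totals and risks**

Total step count: 6. Longest linear sequence: 6 steps, from acacetin 1 to flowerine 13.

Steps most likely to fail:

1. Step 5. Hydride transfer to the hindered, electron-rich C2 may be slow with the bulky ligand and poorly face-selective, so that the flavanone is formed with low enantiomeric purity. The fallback sets out from 10 and comes back at 12. Compound 10 is reduced without asymmetric induction by an achiral copper hydride (Cu(OAc)2, 1,2-bis(diphenylphosphino)benzene, (EtO)2MeSiH, toluene), which should give the racemic silyl enol ether F1 and, after the same mild acid hydrolysis, the racemic 5-O-MOM flavanone F2. F2 is then resolved kinetically by asymmetric transfer hydrogenation with RuCl[(R,R)-TsDPEN](p-cymene) and HCO2H–Et3N in EtOAc, run to a little over half conversion. The catalyst should reduce the (2R) ketone, by hydride attack anti to the aryl group, to the cis-(2R,4R)-flavan-4-ol F3 and leave the (2S) ketone, which is separated by chromatography as 12. Stereocontrol then rests on a ketone reduction that does not touch the prenyl alkene, at the cost of half the material.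

2. Step 3. The sigmatropic sequence may stop after the first shift, with the ortho-dienone rearomatising before the Cope step, or the allyl ether may ionise; the prenyl unit then ends at C6 in its 1,1-dimethylallyl form or is lost. The fallback sets out from 3 and comes back at 10, replacing steps 2 to 4 by a cross-coupling approach. Compound 3 is capped on O5 with 9 and NaH in DMF to give the 5-O-MOM ether F4. Lacking a free 5-hydroxyl to direct attack to C6, F4 should be iodinated at C8 with N-iodosuccinimide in MeCN to give the 8-iodide F5. A Stille coupling of F5 with tributyl(3-methylbut-2-enyl)stannane and Pd(PPh3)4 in DMF at 90 °C should then deliver 10 directly.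

3. Step 2. O-Alkylation of the hydrogen-bonded 5-hydroxyl may be incomplete, and forcing it may bring C-alkylation of the phenoxide at C6 or C8. The fallback sets out from 3 and comes back at 5. It is a Mitsunobu etherification of 3 with 3-methylbut-2-en-1-ol, PPh3 and diisopropyl azodicarboxylate in THF at 0 °C → 25 °C, which activates the alcohol rather than the phenoxide and works under neutral conditions. It makes no new compound (F0).

**Further compounds**

F1 | step 5 | racemic 4-[diethoxy(methyl)silyloxy]-7-methoxy-5-(methoxymethoxy)-2-(4-methoxyphenyl)-8-(3-methylbut-2-enyl)-2H-chromene | COc1ccc(C2C=C(O[Si](C)(OCC)OCC)c3c(OCOC)cc(OC)c(CC=C(C)C)c3O2)cc1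
F2 | step 5 | racemic 7-methoxy-5-(methoxymethoxy)-2-(4-methoxyphenyl)-8-(3-methylbut-2-enyl)chroman-4-one | COc1ccc(C2CC(=O)c3c(OCOC)cc(OC)c(CC=C(C)C)c3O2)cc1
F3 | step 5 | (2R,4R)-7-methoxy-5-(methoxymethoxy)-2-(4-methoxyphenyl)-8-(3-methylbut-2-enyl)chroman-4-ol | COc1ccc([C@H]2C[C@@H](O)c3c(OCOC)cc(OC)c(CC=C(C)C)c3O2)cc1
F4 | step 3 | 7-methoxy-5-(methoxymethoxy)-2-(4-methoxyphenyl)chromen-4-one | COCOc1cc(OC)cc2oc(-c3ccc(OC)cc3)cc(=O)c12
F5 | step 3 | 8-iodo-7-methoxy-5-(methoxymethoxy)-2-(4-methoxyphenyl)chromen-4-one | COCOc1cc(OC)c(I)c2oc(-c3ccc(OC)cc3)cc(=O)c12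
F0 | step 2 | none | none
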